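The data stem from a simulated flask for substances that don't exist, noise included.

**The decision.** We have to choose a temperature for a flask of substrate into which other conformer is fed, and we judge it by y, the share of target (the selectivity) in all that became target or isomer of the product.

| flask | substrate | other conformer | catalyst | temperature | remark | time |
|---|---|---|---|---|---|---|
| south | 0.020 M | 0.34 equiv (fed, over 50 s) | 0.2 mol% | 35 °C | run made earlier |  |
| west | 0.020 M | 0.75 equiv (fed, over 50 s) | 0.2 mol% | 85 °C | run made earlier |  |
| north-west | 0.020 M | 0.50 equiv (fed, over 50 s) | 0.1 mol% | 35 °C | run made earlier |  |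
| ash | 0.020 M | 0.500 equiv (fed, over 50 s) | 0.2 mol% | 130 °C |  | 6.0 min |
| maple | 0.020 M | 0.500 equiv (fed, over 50 s) | 0.2 mol% | 40 °C |  | 6.0 min |
| elm | 0.020 M | 0.500 equiv (fed, over 50 s) | 0.2 mol% | 70 °C |  | 6.0 min |
| cedar | 0.020 M | 0.500 equiv (fed, over 50 s) | 0.2 mol% | 100 °C |  | 6.0 min |

| run | time / min | target / % | isomer of the product / % |
|---|---|---|---|
| south | 60.0 | 66 | 36 |
| south | 120 | 65 | 37 |
| south | 180 | 65 | 39 |
| south | 300 | 66 | 34 |
| south | 480 | 65 | 36 |
| south | 900 | 63 | 34 |
| west | 5.00 | 47 | 53 |
| west | 12.0 | 47 | 52 |
| west | 25.0 | 46 | 54 |
| west | 40.0 | 48 | 55 |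
| west | 60.0 | 47 | 53 |
| west | 80.0 | 49 | 52 |
| north-west | 80.0 | 55 | 46 |
| north-west | 240 | 54 | 48 |
| north-west | 360 | 53 | 48 |
| north-west | 600 | 55 | 48 |
| north-west | 900 | 55 | 47 |

(scatter of a reading: 1.5 percentage points)

* the best flask by share of target in all that became target or isomer of the product; "all alike" if 1.5 percentage points covers them all (ash / maple / elm / cedar / all alike)
* share of target in all that became target or isomer of the product, ash
* share of target in all that became target or isomer of the product, maple
* share of target in all that became target or isomer of the product, elm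
* share of target in all that became target or isomer of the product, cedar

- in a conversion other conformer counts as not yet reacted
- a reading or a percentage of target counts all its forms, free or not

**Reading the runs.** Within each earlier run the readings show no drift beyond the scatter of 1.5 percentage points, so each run gives one y. The south run gives 64.4 %. Now let e be the equivalents of other conformer, and let f, one divided by one plus e, be the substrate's part of the charge. In the south run f is 74.6 %, so y falls short of it.

**Retention.** We call ρ = y/f the retention 0.862; that is its reading for the south run. Retention under one means that isomer of the product holds more than the other conformer's part of the charge. The west run, at 85 °C, reads 0.824. The north-west run, with 0.1 mol% of catalyst, reads 0.802.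

**Our reckoning.** Maple, at 40 °C with 0.2 mol% of catalyst, resembles the south run, at 35 °C with 0.2 mol%, so we carry that ρ over and multiply by maple's f: y = 57.5 %. The west ρ gives 54.9 % for a hot flask at this charge, which is lower, so we would choose maple.

**The forecast.** It names maple, with 58 % for maple, 56 % for elm, 54 % for cedar and 52 % for ash, its maple value standing a little above ours. Of the leak to isomer it says: “This looks like an uncatalysed route competing with the catalysed one”.

**The result.** The best flask is maple, with 57.0 %, against 50.2 % for elm, 48.3 % for cedar and 50.2 % for ash.

    substrate ⇌ other conformer (K = 0.840, k = 0.0637 min⁻¹, Ea = 101 kJ mol⁻¹, ΔH = −2.00 kJ mol⁻¹)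
    substrate + catalyst → catalyst + target (k = 9090 M⁻¹ min⁻¹, Ea = 47.0 kJ mol⁻¹)
    catalyst + other conformer → catalyst + isomer of the product (k = 18300 M⁻¹ min⁻¹, Ea = 43.0 kJ mol⁻¹)
    catalyst + target ⇌ idle complex (K = 139 M⁻¹, k = 59.5 M⁻¹ min⁻¹, Ea = 64.0 kJ mol⁻¹, ΔH = −28.0 kJ mol⁻¹)
    (constants at 40 °C)

**The neighbour.** Maple's own retention at 6.00 min comes out at 0.854, close to the carried 0.862, while elm's is 0.753 and cedar's 0.725, both lower than the west reading 0.824. Take now a neighbour of maple, the same flask with 0.120 equiv of other conformer. Its f is 89.3 %, and the carried ρ makes y = 77.0 %. That neighbour gives 76.6 %, and at 6.00 min it holds, in percent of the substrate and other conformer together charged, 58.6 % of target, all its forms counted, and 18.6 % of substrate.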